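## Retrosynthetic overview

1. Target ⇐ global Si–O cleavage ⇐ chelation-controlled reduction (sets the carbinol centre) of an all-cis 2-aroyl-3-aryl-4-silyloxytetrahydrofuran.
2. Tetrahydrofuran ring (formed last) ⇐ one-carbon ring expansion of a cis-2-aryl-3-silyloxyoxetane by the copper carbenoid of an aryl diazomethyl ketone. The benzylic oxetane carbon shifts 1,2 from oxygen to the carbenoid carbon, making C2–C3 and setting C2.
3. Oxetane ring (formed first, carries C3 and C4) ⇐ cis-selective hydride reduction of a 2-aryloxetan-3-one ⇐ gold-catalysed oxidative cyclisation of an (S)-aryl propargylic alcohol ⇐ enantioselective alkynylation of O-TIPS vanillin.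
4. Diazo ketone ⇐ aroyl chloride + Me3SiCHN2 ⇐ Pinnick oxidation of the same aldehyde.
5. O-TIPS vanillin ⇐ vanillin ⇐ guaiacol + glyoxylic acid ⇐ catechol + MeI. Both arenes come from this one aldehyde.

Notation: Ar = 3-methoxy-4-[(triisopropylsilyl)oxy]phenyl. Tetrahydrofuran locants used throughout: O1, C2 (bears the side chain), C3 (aryl), C4 (oxygen), C5 (CH2).

Assumption: the ligand antipode named in step 4 is taken to be the one that gives the configuration shown; if the sense of induction is the opposite, the mirror-image ligand is used.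

## Route

Step 1
Reactants: 1 catechol
Product: 2 guaiacol (2-methoxyphenol)
Conditions: MeI (1.0 equiv), K2CO3 (1.0 equiv), acetone, 56 °C; base extraction and distillation
Reagents that add atoms: iodomethane, CI
Why: Williamson mono-O-methylation with one equivalent of base and MeI; guaiacol is separated from veratrole and unreacted catechol by extraction and distillation.

Step 2
Reactants: 2 guaiacol; 3 glyoxylic acid (used as the monohydrate)
Product: 6 vanillin (4-hydroxy-3-methoxybenzaldehyde), via 4-hydroxy-3-methoxymandelic acid 4 (not isolated), via (4-hydroxy-3-methoxyphenyl)glyoxylic acid 5 (not isolated)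
Conditions: NaOH, H2O, 30 °C; then CuSO4 (cat.), air, 95 °C; then H2SO4 to pH 3
Reagents that add atoms: none
Why: Electrophilic aromatic hydroxyalkylation of the phenoxide by glyoxylate para to the OH, then copper-catalysed aerobic oxidation of the mandelate and decarboxylation of the aryl glyoxylate (the industrial guaiacol–glyoxylic acid vanillin process); no stereocentre.

Step 3
Reactants: 6 vanillin
Product: 7 3-methoxy-4-[(triisopropylsilyl)oxy]benzaldehyde (ArCHO)
Conditions: TIPSCl, imidazole, DMF, 23 °C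
Reagents that add atoms: triisopropylsilyl chloride, CC(C)[Si](Cl)(C(C)C)C(C)C
Why: Phenol silylation; the aryl TIPS ether is chosen because it survives K2CO3/MeOH, organozinc, hydride, chlorite and carbenoid conditions and is removed by fluoride at the end.

Step 4
Reactants: 7 ArCHO; 8 trimethylsilylacetylene
Product: 10 (S)-1-Ar-prop-2-yn-1-ol, via (R)-C-silylated propargylic alcohol 9 (not isolated)
Conditions: (S,S)-ProPhenol (10 mol %), ZnMe2 (3 equiv), 8 (3 equiv), Ph3P=O (20 mol %), toluene, 4 °C; aq NH4Cl; then K2CO3 (cat.), MeOH, 0 °C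
Reagents that add atoms: none
Why: Dinuclear zinc/ProPhenol-catalysed enantioselective alkynylzinc addition to the aryl aldehyde (Si-face attack) sets the carbinol centre, (R) for the silylalkyne and (S) after methanolytic C-desilylation, which the aryl TIPS ether tolerates.

Step 5
Reactants: 10 (S)-1-Ar-prop-2-yn-1-ol
Product: 11 (R)-2-Ar-oxetan-3-one
Conditions: (IPr)AuNTf2 (5 mol %), 8-methylquinoline N-oxide (1.5 equiv), ClCH2CH2Cl, 0 to 23 °C, no acid additive
Reagents that add atoms: 8-methylquinoline N-oxide, Cc1cccc2ccc[n+]([O-])c12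
Why: Gold-catalysed alkyne oxidation gives an α-oxo carbene of monovalent gold at the terminal carbon, which the propargylic OH traps by intramolecular O–H insertion to close the oxetan-3-one; the C–O stereocentre is not touched (descriptor changes from S to R only by priority).

Step 6
Reactants: 11 (R)-2-Ar-oxetan-3-one
Product: 12 (2R,3R)-2-Ar-oxetan-3-ol (cis)
Conditions: LiBH(s-Bu)3, THF, −78 °C; then H2O
Reagents that add atoms: none
Why: Ketone reduction by a bulky hydride that attacks the oxetanone face opposite the 2-aryl group, giving the cis alcohol (3R); at −78 °C reduction outruns enolisation.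

Step 7
Reactants: 12 (2R,3R)-2-Ar-oxetan-3-ol
Product: 13 tert-butyl{[(2R,3R)-2-Ar-oxetan-3-yl]oxy}dimethylsilane (cis)
Conditions: TBSCl, imidazole, DMF, 23 °C
Reagents that add atoms: tert-butyldimethylsilyl chloride, CC(C)(C)[Si](C)(C)Cl
Why: Silyl ether formation masks the OH against O–H insertion in step 10; no stereocentre is touched.

Step 8
Reactants: 7 ArCHO
Product: 14 3-methoxy-4-[(triisopropylsilyl)oxy]benzoic acid
Conditions: NaClO2, NaH2PO4, 2-methyl-2-butene, t-BuOH/H2O, 23 °C
Reagents that add atoms: sodium chlorite, [Na+].[O-]Cl=O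
Why: Pinnick oxidation of the aldehyde; the alkene scavenges HOCl so the electron-rich ring is not chlorinated.

Step 9
Reactants: 14 the benzoic acid; 15 (trimethylsilyl)diazomethane
Product: 17 2-diazo-1-Ar-ethan-1-one, via aroyl chloride 16 (not isolated)
Conditions: (COCl)2, DMF (cat.), CH2Cl2, 0 to 23 °C; evaporate; then 15 (2 equiv), MeCN/THF, 0 °C
Reagents that add atoms: none
Why: Acid chloride formation, then Arndt–Eistert-type C-acylation of the silyl diazomethane with loss of the silyl group to chloride gives the terminal diazo ketone.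

Step 10
Reactants: 13 cis-oxetane silyl ether; 17 diazo ketone
Product: 18 [(2S,3S,4S)-3-Ar-4-[(tert-butyldimethylsilyl)oxy]tetrahydrofuran-2-yl](Ar)methanone (all three ring substituents cis)
Conditions: [Cu(MeCN)4]PF6 (5 mol %), t-Bu-box (6 mol %, enantiomer chosen for the 2S configuration of 18), 4 Å MS, CH2Cl2, 25 °C; 17 (1.5 equiv) added over 6 h
Reagents that add atoms: none
Why: Proposed new method: monovalent-copper/bis(oxazoline)-catalysed ring expansion of a 2-aryl-3-silyloxyoxetane with an aryl diazomethyl ketone, in which the copper carbenoid from 17 is attacked by the oxetane oxygen on the face anti to the cis aryl and OTBS groups to give a copper-associated oxonium ylide, ring strain (about 25 kcal/mol) then drives a Stevens-type [1,2]-shift of the benzylic carbon from oxygen to the ylide carbon (caged radical-pair or ion-pair recombination, so the benzylic centre keeps its configuration and stays cis to OTBS), and the chiral ligand on the metal-bound ylide selects the face of the carbenoid carbon, the matched ligand giving the 2,3-cis ketone (C2 S); closest known reaction type: copper-catalysed, ligand-controlled ring expansion of 2-aryloxetanes with diazoacetates to 2,3-disubstituted tetrahydrofuran-2-carboxylates, not yet shown for diazo ketones or for 2,3-disubstituted 3-oxygenated oxetanes.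

Step 11
Reactants: 18 the all-cis ketone
Product: 19 (R)-[(2S,3S,4S)-3-Ar-4-[(tert-butyldimethylsilyl)oxy]tetrahydrofuran-2-yl](Ar)methanol
Conditions: Zn(BH4)2, Et2O, −40 to −20 °C; then H2O
Reagents that add atoms: none
Why: Chelation-controlled (Cram-chelate) reduction of the α-alkoxy ketone: zinc bridges the carbonyl and ring oxygens and hydride enters from the side of the C2–H, giving the anti (erythro) (R)-carbinol; the low temperature avoids epimerisation at C2.

Step 12
Reactants: 19 the tris-silyl ether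
Product: 20 (3S,4R,5S)-5-[(R)-hydroxy(4-hydroxy-3-methoxyphenyl)methyl]-4-(4-hydroxy-3-methoxyphenyl)oxolan-3-ol (route locants: 2S,3R,4S, all-cis ring)
Conditions: Bu4NF/AcOH (1:1, 4 equiv), THF, 0 to 23 °C
Reagents that add atoms: none
Why: Fluoride-mediated Si–O cleavage of the two aryl TIPS ethers and the secondary TBS ether, buffered with AcOH so the freed p-hydroxybenzyl alcohol does not ionise to a quinone methide; no stereocentre is touched.

## Compound list

1 | catechol | Oc1ccccc1O | starting material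
2 | guaiacol | COc1ccccc1O | intermediate
3 | glyoxylic acid | OC(=O)C=O | starting material
4 | 4-hydroxy-3-methoxymandelic acid (racemic, formed in the flask) | COc1cc(C(O)C(O)=O)ccc1O | intermediate
5 | (4-hydroxy-3-methoxyphenyl)glyoxylic acid (formed in the flask) | COc1cc(C(=O)C(O)=O)ccc1O | intermediate
6 | vanillin | COc1cc(C=O)ccc1O | intermediate
7 | 3-methoxy-4-[(triisopropylsilyl)oxy]benzaldehyde | COc1cc(C=O)ccc1O[Si](C(C)C)(C(C)C)C(C)C | intermediate
8 | trimethylsilylacetylene | C#C[Si](C)(C)C | starting material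
9 | (R)-1-Ar-3-(trimethylsilyl)prop-2-yn-1-ol (formed in the flask) | COc1cc([C@H](C#C[Si](C)(C)C)O)ccc1O[Si](C(C)C)(C(C)C)C(C)C | intermediate
10 | (S)-1-Ar-prop-2-yn-1-ol | COc1cc([C@H](C#C)O)ccc1O[Si](C(C)C)(C(C)C)C(C)C | intermediate
11 | (R)-2-Ar-oxetan-3-one | COc1cc([C@H]2OCC2=O)ccc1O[Si](C(C)C)(C(C)C)C(C)C | intermediate
12 | (2R,3R)-2-Ar-oxetan-3-ol (cis) | COc1cc([C@H]2OC[C@H]2O)ccc1O[Si](C(C)C)(C(C)C)C(C)C | intermediate
13 | tert-butyl{[(2R,3R)-2-Ar-oxetan-3-yl]oxy}dimethylsilane (cis) | COc1cc([C@H]2OC[C@H]2O[Si](C)(C)C(C)(C)C)ccc1O[Si](C(C)C)(C(C)C)C(C)C | intermediate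
14 | 3-methoxy-4-[(triisopropylsilyl)oxy]benzoic acid | COc1cc(C(O)=O)ccc1O[Si](C(C)C)(C(C)C)C(C)C | intermediate
15 | (trimethylsilyl)diazomethane | C[Si](C)(C)C=[N+]=[N-] | starting material
16 | 3-methoxy-4-[(triisopropylsilyl)oxy]benzoyl chloride (formed in the flask) | COc1cc(C(Cl)=O)ccc1O[Si](C(C)C)(C(C)C)C(C)C | intermediate
17 | 2-diazo-1-Ar-ethan-1-one | COc1cc(C(=O)C=[N+]=[N-])ccc1O[Si](C(C)C)(C(C)C)C(C)C | intermediate
18 | [(2S,3S,4S)-3-Ar-4-[(tert-butyldimethylsilyl)oxy]tetrahydrofuran-2-yl](Ar)methanone (all-cis) | COc1cc([C@H]2[C@@H](C(=O)c3ccc(O[Si](C(C)C)(C(C)C)C(C)C)c(OC)c3)OC[C@H]2O[Si](C)(C)C(C)(C)C)ccc1O[Si](C(C)C)(C(C)C)C(C)C | intermediate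
19 | (R)-[(2S,3S,4S)-3-Ar-4-[(tert-butyldimethylsilyl)oxy]tetrahydrofuran-2-yl](Ar)methanol | COc1cc([C@H]2[C@@H]([C@H](O)c3ccc(O[Si](C(C)C)(C(C)C)C(C)C)c(OC)c3)OC[C@H]2O[Si](C)(C)C(C)(C)C)ccc1O[Si](C(C)C)(C(C)C)C(C)C | intermediate
20 | (3S,4R,5S)-5-[(R)-hydroxy(4-hydroxy-3-methoxyphenyl)methyl]-4-(4-hydroxy-3-methoxyphenyl)oxolan-3-ol | COc1cc([C@H]2[C@@H]([C@H](O)c3ccc(O)c(OC)c3)OC[C@H]2O)ccc1O | target

## Step count and risks

Total steps: 12. Longest linear sequence: 10 (steps 1–7, then 10–12); steps 8 and 9 form the two-step branch that joins at step 10.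

Steps most likely to fail:

1. Step 10 (proposed ring expansion with the diazo ketone). The risks are poor ylide formation at the hindered cis-oxetane, loss of configuration at the electron-rich benzylic carbon during the shift, or the wrong C2 epimer. Fallback (known chemistry): set out from 13 and come back at 18. Oxetane 13 is ring-expanded with ethyl diazoacetate under CuOTf and a chiral bipyridine or bis(azaferrocene) ligand (the established ligand-controlled oxetane to tetrahydrofuran-2-carboxylate reaction) to ethyl (2S,3S,4S)-3-Ar-4-[(tert-butyldimethylsilyl)oxy]tetrahydrofuran-2-carboxylate F1. F1 is converted with MeNH(OMe)·HCl and i-PrMgCl at −20 °C into the N-methoxy-N-methylamide F2. The aryl nucleophile is made from guaiacol 2 by NBS bromination to 4-bromo-2-methoxyphenol F3, silylation (TIPSCl, imidazole) to (4-bromo-2-methoxyphenoxy)triisopropylsilane F4, and bromine–lithium exchange (n-BuLi, −78 °C) to the aryllithium F5. F5 adds to F2 to give ketone 18, so the aryl–carbonyl bond is made by organolithium addition instead of being carried in the carbenoid.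

2. Step 5 (gold-catalysed oxetan-3-one formation). The electron-rich benzylic propargylic alcohol may undergo Meyer–Schuster rearrangement or ionise, and the α-aryl ketone 11 may racemise. Fallback: set out from 7 and come back at 12, avoiding gold and the enolisable ketone. Aldehyde 7 is treated with Brown's (Z)-γ-(4-methoxybenzyloxy)allyl-B(Ipc)2 reagent (the Ipc antipode that attacks the Si face) to give syn-(1R,2R)-2-[(4-methoxybenzyl)oxy]-1-Ar-but-3-en-1-ol F6. Oxidative cleavage (OsO4 cat., NaIO4) and NaBH4 reduction give (1R,2R)-2-[(4-methoxybenzyl)oxy]-1-Ar-propane-1,3-diol F7. One-pot treatment with n-BuLi and TsCl gives the primary tosylate F8, and a second equivalent of n-BuLi closes it by 4-exo Williamson etherification to (2R,3R)-3-[(4-methoxybenzyl)oxy]-2-Ar-oxetane F9. DDQ in CH2Cl2/pH 7 buffer removes the benzyl-type ether to give 12.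

3. Step 4 (enantioselective alkynylation). The electron-rich aldehyde may give only moderate ee, and the TIPS ether may suffer in K2CO3/MeOH. Fallback: set out from 7 and come back at 10, setting the centre by C=O reduction instead of C–C formation. Aldehyde 7 is treated with LiC≡CSiMe3 to give racemic 1-Ar-3-(trimethylsilyl)prop-2-yn-1-ol F10. MnO2 oxidation gives the ynone 1-Ar-3-(trimethylsilyl)prop-2-yn-1-one F11. Reduction with the Corey–Bakshi–Shibata oxazaborolidine (the antipode giving the R alcohol) and BH3·SMe2 gives 9, which is desilylated (K2CO3, MeOH) to 10.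

## Further compounds

F1 | step 10 | ethyl (2S,3S,4S)-3-Ar-4-[(tert-butyldimethylsilyl)oxy]tetrahydrofuran-2-carboxylate | COc1cc([C@H]2[C@@H](C(=O)OCC)OC[C@H]2O[Si](C)(C)C(C)(C)C)ccc1O[Si](C(C)C)(C(C)C)C(C)C
F2 | step 10 | (2S,3S,4S)-3-Ar-4-[(tert-butyldimethylsilyl)oxy]-N-methoxy-N-methyltetrahydrofuran-2-carboxamide | COc1cc([C@H]2[C@@H](C(=O)N(C)OC)OC[C@H]2O[Si](C)(C)C(C)(C)C)ccc1O[Si](C(C)C)(C(C)C)C(C)C
F3 | step 10 | 4-bromo-2-methoxyphenol | COc1cc(Br)ccc1O
F4 | step 10 | (4-bromo-2-methoxyphenoxy)triisopropylsilane | COc1cc(Br)ccc1O[Si](C(C)C)(C(C)C)C(C)C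
F5 | step 10 | {3-methoxy-4-[(triisopropylsilyl)oxy]phenyl}lithium | COc1cc([Li])ccc1O[Si](C(C)C)(C(C)C)C(C)C
F6 | step 5 | (1R,2R)-2-[(4-methoxybenzyl)oxy]-1-Ar-but-3-en-1-ol | COc1cc([C@H]([C@H](OCc2ccc(OC)cc2)C=C)O)ccc1O[Si](C(C)C)(C(C)C)C(C)C
F7 | step 5 | (1R,2R)-2-[(4-methoxybenzyl)oxy]-1-Ar-propane-1,3-diol | COc1cc([C@H]([C@H](OCc2ccc(OC)cc2)CO)O)ccc1O[Si](C(C)C)(C(C)C)C(C)C
F8 | step 5 | (2R,3R)-3-hydroxy-2-[(4-methoxybenzyl)oxy]-3-Ar-propyl 4-methylbenzenesulfonate | COc1cc([C@H]([C@H](OCc2ccc(OC)cc2)COS(=O)(=O)c2ccc(C)cc2)O)ccc1O[Si](C(C)C)(C(C)C)C(C)C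
F9 | step 5 | (2R,3R)-3-[(4-methoxybenzyl)oxy]-2-Ar-oxetane | COc1cc([C@H]2OC[C@H]2OCc3ccc(OC)cc3)ccc1O[Si](C(C)C)(C(C)C)C(C)C
F10 | step 4 | racemic 1-Ar-3-(trimethylsilyl)prop-2-yn-1-ol | COc1cc(C(O)C#C[Si](C)(C)C)ccc1O[Si](C(C)C)(C(C)C)C(C)C
F11 | step 4 | 1-Ar-3-(trimethylsilyl)prop-2-yn-1-one | COc1cc(C(=O)C#C[Si](C)(C)C)ccc1O[Si](C(C)C)(C(C)C)C(C)C
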